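Locants C2 to C8a are the isoflavone numbering of the target and are used for the corresponding carbons of every ring A intermediate. C1'' to C4'' is the hydroxylated C6 side chain and C2'' is its carbinol carbon.

## Analysis of the target

The target is an isoflavone: a 4H-chromen-4-one (rings A and C) with a 2,4-dihydroxyphenyl ring B on C3 and hydrogen on C2. Ring A is hexasubstituted. Oxygen sits on C5 (hydroxyl), C7 (hydroxyl) and C8a (O1 of ring C), and carbon sits on C4a (the C4 carbonyl), C6 (a 2-hydroxy-3-methylbut-3-enyl chain) and C8 (a prenyl group). The only stereocentre is C2'' (R), a secondary allylic carbinol next to an isopropenyl group, so only absolute configuration has to be secured and then kept away from ionising or enolising conditions. The sensitive groups are: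
- the prenyl olefin beside the C7 hydroxyl, which closes to a chroman under acid;
- the isopropenyl carbinol, open to alkene protonation, allylic ionisation and cyclisation onto O5 or O7;
- four oxidisable phenols;
- the C2=C3 enone of ring C, which strong nucleophiles open.

Ring C is routine. The hard part is ring A: two different carbon chains must be placed on C6 and C8 of a phloroglucinol nucleus whose three oxygens are nearly equivalent, and ring C must close on O8a and not on O5. The strategy rests on the alternating pattern O5/C6/O7/C8/O8a/C4a. C7 with its oxygen is read as a ketene carbonyl, C8 and C8a as an oxygen-substituted alkyne, and C4a, C5 and C6 as the three remaining carbons of a 3-alkoxycyclobutenone. A cyclobutenone–ynol ether benzannulation then fixes every substituent by connectivity and delivers the three oxygens in three different states.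

## Retrosynthetic reasoning

**Protecting groups (34 from 33 from 32).** Target 34 arises from 33 by loss of three acetal groups and one silyl ether, and 33 from 32 by cleavage of the C5 ethyl ether. The C5 ether is cut only after ring C exists, because the C4 carbonyl then singles it out: a Lewis acid chelated between O4 and O5 activates this ether alone. Until then the ether keeps O5 out of the ring closure.

**Ring C (32 from 30).** The bonds O1–C2 and C2–C3 are cut, removing C2 as a one-carbon unit and leading to the 2-hydroxydeoxybenzoin 30. This is preferred to a C3–aryl coupling, which would need halogenation of an electron-rich chromone carrying two olefins. The forward reaction must condense a formyl equivalent on the activated methylene (enaminone 31) and close on O8a. That is certain because O8a is the only free phenol of 30, released from the silyl ether 29.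

**C4–C4a (29 from 21 and 25).** Ketone 29 is cut, through carbinol 28, between the carbonyl carbon and C4a into aryl bromide 21 and aldehyde 25. An acid-mediated acylation of ring A is excluded by the prenyl group, the acetals and the silyl ethers. A C4a carbanion (aryllithium 26, arylcerium 27) at low temperature tolerates them all. Bromide 21 comes from 20 by substitution at the one free ring position, and 20 from phenol 19 by capping O7.

**Ring A, the key disconnection (19 from 14 and 4).** Three bonds of 19 are cut: C7–C8, C4a–C8a and C6–C7. This gives cyclobutenone 14 and siloxyalkyne 4. The cut is made here because it is the only one that turns the regiochemical problem of ring A into a connectivity problem. Ring C2, C3 and C4 of 14 become C4a, C5 and C6, the carbonyl of 14 becomes C7–OH, and the alkyne carbons of 4 become C8 and C8a. The gain is a fully substituted ring with O7 free, O8a silylated and O5 alkylated, which later decides the direction of ring C closure. The forward reaction must control the orientation of the alkyne in the cycloaddition to vinylketene 15 and must prefer the alkyne to the two olefins.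

**Siloxyalkyne 4 from 1.** The O–Si bond and the bond between the prenyl methylene and the alkyne are cut. Ester 1 is homologated by one carbenoid carbon to ynolate 3 (through 2), so the ester carbonyl carbon becomes the oxygen-bearing alkyne carbon.

**Cyclobutenone 14 from 11 and 12.** The four-membered ring is cut at C1–C2 and C3–C4 into ketene 13 and ethoxyacetylene 12. Ketene 13 comes from acid chloride 11, and 11 from the doubly silylated hydroxy acid 10, which is the opened form (through salt 9) of lactone 8.

**Lactone 8 from 5.** The stereocentre is taken from the chiral pool. The isopropenyl group is cut at its C=CH2 bond (methylenation of ketone 7) and at its C–CH3 bond (7 from acid chloride 6 of acid 5). Neither forward step touches the C–O bond of the stereocentre, and both avoid base.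

**Aldehyde 25 from 22.** Acid 22 is esterified (23), protected (24) and reduced to the aldehyde oxidation level.

## Alternatives that were turned down

**Alternative 1: ring A folded onto a lactone.** Ring A is disconnected at C4a–C5. The precursor is the pyranone A1, in which ring C already exists and C5 to C8 hang from it as an α-acyl-γ-lactone. In the forward step an amidine base forms the extended enolate through C8, pyranone carbon C4a attacks the lactone carbonyl, ring A closes and aromatises, and the lactone oxygen is released as the C2'' hydroxyl, giving A2.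
- For it: ring A appears with O5 and O7 already free and the side-chain hydroxyl unmasked in the same step. Only the ring B acetals remain, and the stereocentre comes from the same lactone 8. On protecting-group economy at the end it is stronger than the chosen route.
- Against it: the most acidic site of A1 is the lactone α-carbon between two carbonyls. Its enolate forms first and switches off the very lactone carbonyl that must be attacked, so a dianion is needed. Retro-Claisen cleavage and opening of the pyranone at C2 then compete. A1 itself needs a long assembly of a 3-aryl-pyranone acetic acid unit with lactone 8.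
- Comparison: the chosen route spends more steps on protecting groups, but its ring-forming event has a well-understood pericyclic course and its precursor is reached in few steps.

**Alternative 2: rhodium-catalysed annulation for ring C.** The cuts are C3–C4 and O1–C2. Salicylaldehyde A3 and aryl(silyl)alkyne A4 are joined by [RhCl2(C5Me5)]2 (trivalent rhodium) with Cu(OAc)2 (divalent copper) as oxidant. Aldehyde C–H activation, alkyne insertion and C–O reductive elimination give the 2-silyl isoflavone A5.
- For it: two bonds of ring C and the whole of ring B arrive in one step, and no enolisable aldehyde or aryllithium is needed. On convergence at ring C it is stronger.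
- Against it: it does not address ring A. A3 is a hexasubstituted ring with the same differentiation problem and would itself have to come from something like 19. The aldehyde of A3 is flanked by two ortho substituents. The prenyl and isopropenyl olefins can insert into the acyl–rhodium hydride (hydroacylation) or be oxidised under the copper conditions. A desilylation step is added.
- Comparison: the chosen route closes ring C with a metal-free one-carbon condensation and puts its risk where the structural problem lies.

**Alternative 3: aryne annulation for ring C.** The cuts are O1–C8a and C4–C4a. CsF converts silyl triflate A6 into aryne A7. The enol oxygen of the formylated arylacetate A8 adds at C8a and the resulting C4a anion acylates on the ester, giving A9.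
- For it: it is metal-free and forms two bonds at once. The regiochemistry is electronically sound, since the nucleophile should add distal to the C5 oxygen and place the anion beside it. O5 is an acetal, so the end of the route is a single acid step. On that point it is stronger than the chosen route, which has to cleave an ethyl ether.
- Against it: A6 is a hexasubstituted ortho-silyl aryl triflate, which needs a fully differentiated ring A plus a silyl migration and a triflation. C8a of A7 is shielded by the prenyl group. The ambident enol of A8 can add through carbon.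
- Comparison: the chosen route builds the differentiated ring A in one step from two small fragments, which this alternative presupposes.

Key step: step 8

Remark on the chemistry: the ring carbon C4 of 14 and the carbinol carbon of 28 are formed as mixtures of epimers, and both centres are later destroyed. The starting materials 1, 5, 12 (as its hexane solution) and 22 are taken to be purchasable.

## Route

Step 1
Reactants: 1 ethyl 4-methylpent-3-enoate
Product: 4 triisopropyl(5-methylhex-4-en-1-ynyloxy)silane, via lithium dibromoenolate 2 (not isolated), via lithium ynolate 3 (not isolated)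
Conditions: CH2Br2, lithium 2,2,6,6-tetramethylpiperidide, THF, −78 °C; LiN(SiMe3)2; n-BuLi, −78 °C → rt; i-Pr3SiCl, 0 °C → rt
Reagents that add atoms: dibromomethane, BrCBr; chlorotriisopropylsilane, CC(C)[Si](Cl)(C(C)C)C(C)C
Why: Kowalski ester homologation stopped at the ynolate: LiCHBr2 adds to the ester carbonyl, the amide base gives dibromoenolate 2, and bromine–lithium exchange triggers the 1,2-shift to ynolate 3. The bulky silyl chloride reacts on oxygen and gives the isolable triisopropylsilyl ynol ether.

Step 2
Reactants: 5 (R)-5-oxotetrahydrofuran-2-carboxylic acid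
Product: 6 (R)-5-oxotetrahydrofuran-2-carbonyl chloride
Conditions: (COCl)2, cat. DMF, CH2Cl2, 0 °C → rt
Reagents that add atoms: oxalyl chloride, O=C(Cl)C(=O)Cl
Why: Acid chloride formation through the chloroiminium (Vilsmeier-type) intermediate. No base is present, so no ketene forms and the α-oxygenated stereocentre keeps its configuration.

Step 3
Reactants: 6 (R)-5-oxotetrahydrofuran-2-carbonyl chloride
Product: 7 (R)-5-acetyldihydrofuran-2(3H)-one
Conditions: CuI, MeLi (2 equiv), Et2O, 0 °C; then 6, −78 °C
Reagents that add atoms: lithium dimethylcuprate, [Li+].C[Cu-]C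
Why: Acylation of a Gilman cuprate by an acid chloride. At −78 °C the cuprate attacks neither the lactone nor the ketone product, and the non-basic medium leaves the enolisable stereocentre intact.

Step 4
Reactants: 7 (R)-5-acetyldihydrofuran-2(3H)-one
Product: 8 (R)-5-(prop-1-en-2-yl)dihydrofuran-2(3H)-one
Conditions: Zn, CH2Br2, TiCl4, THF–CH2Cl2, 0 °C → rt
Reagents that add atoms: dibromomethane, BrCBr
Why: Lombardo methylenation. The reagent is not basic, so the α-acyloxy ketone should not epimerise as it might with a phosphorus ylide, and it converts ketones in preference to lactone carbonyls.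

Step 5
Reactants: 8 (R)-5-(prop-1-en-2-yl)dihydrofuran-2(3H)-one
Product: 10 tert-butyldimethylsilyl (R)-4-(tert-butyldimethylsilyloxy)-5-methylhex-5-enoate, via potassium hydroxy carboxylate 9 (not isolated)
Conditions: KOH (1 equiv), MeOH–H2O, rt; evaporate to dryness; t-BuMe2SiCl, imidazole, DMF, rt
Reagents that add atoms: potassium hydroxide, [K+].[OH-]; tert-butylchlorodimethylsilane, CC(C)(C)[Si](C)(C)Cl
Why: Saponification of the γ-lactone, then silylation of the dry salt without acidification, because the free hydroxy acid would relactonise. The silyl chloride caps both the secondary alcohol and the carboxylate, and the C–O bond of the stereocentre is never broken.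

Step 6
Reactants: 10 tert-butyldimethylsilyl (R)-4-(tert-butyldimethylsilyloxy)-5-methylhex-5-enoate
Product: 11 (R)-4-(tert-butyldimethylsilyloxy)-5-methylhex-5-enoyl chloride
Conditions: (COCl)2, cat. DMF, CH2Cl2, 0 °C → rt; used at once
Reagents that add atoms: oxalyl chloride, O=C(Cl)C(=O)Cl
Why: Silyl esters exchange with the chloroiminium salt to give acid chlorides and the silyl chloride under neutral conditions. No HCl is formed, so the allylic silyl ether and the olefin survive. The product is used immediately because a γ-silyloxy acid chloride can relactonise on standing.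

Step 7
Reactants: 11 (R)-4-(tert-butyldimethylsilyloxy)-5-methylhex-5-enoyl chloride; 12 ethoxyacetylene
Product: 14 3-ethoxy-4-[(R)-2-(tert-butyldimethylsilyloxy)-3-methylbut-3-enyl]cyclobut-2-enone, via ketene 13 (not isolated)
Conditions: Et3N, excess 12, Et2O, slow addition of 11, 0 °C → rt
Reagents that add atoms: none
Why: Dehydrochlorination gives the monoalkylketene 13, which undergoes the ketene–alkoxyalkyne [2+2] cycloaddition. The terminal alkyne carbon bonds to the ketene carbonyl carbon, which places ethoxy on C3 and the chain on C4. The new ring stereocentre forms as a mixture and is erased in step 8.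

Step 8
Reactants: 14 3-ethoxy-4-[(R)-2-(tert-butyldimethylsilyloxy)-3-methylbut-3-enyl]cyclobut-2-enone; 4 triisopropyl(5-methylhex-4-en-1-ynyloxy)silane
Product: 19 3-ethoxy-2-[(2R)-2-(tert-butyldimethylsilyloxy)-3-methylbut-3-enyl]-6-(3-methylbut-2-enyl)-5-(triisopropylsilyloxy)phenol, via vinylketene 15 (not isolated), via vinylcyclobutenone 16 (not isolated), via dienylketene 17 (not isolated), via cyclohexadienone 18 (not isolated)
Conditions: PhMe, 80 °C, then 110 °C, sealed tube, Ar
Reagents that add atoms: none
Why: The closest known reaction type is the Danheiser benzannulation of a cyclobutenone with a siloxyalkyne, used here on a 3-ethoxy-4-alkylcyclobutenone. Thermal conrotatory 4π-electron opening of 14 breaks the bond between the carbonyl carbon and C4, with the C4 chain turning outward, and gives vinylketene 15. Siloxyalkyne 4 adds to the ketene C=C in a [2+2] cycloaddition: its nucleophilic prenyl-bearing carbon bonds to the ketene carbonyl carbon (C7–C8) and its oxygen-bearing carbon to the ketene α-carbon (C4a–C8a), giving 16. A second 4π opening gives dienylketene 17, ring A closes by thermal disrotatory 6π-electron electrocyclisation (C6–C7, six-membered ring), and cyclohexadienone 18 tautomerises irreversibly to phenol 19. No stereocentre is created: the sp3 ring centres of 14, 16 and 18 become sp2, and C2'' lies outside the reacting array and carries no acidic hydrogen, so it stays R. The step needs regiocontrol in the ketene–alkyne cycloaddition, which the oxygen donor of 4 secures by making its β-carbon the nucleophile. It also needs chemoselectivity for the alkyne over the prenyl and isopropenyl olefins, which follows from the far higher ketenophilicity of an ynol ether. Opening of 16 is reversible and only the isomer of 17 with the ketene and the vinyl terminus cis can cyclise, so the geometry at that bond corrects itself. The ring emerges with O7 as a free phenol, O8a as a silyl ether and O5 as an ethyl ether.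

Step 9
Reactants: 19 3-ethoxy-2-[(2R)-2-(tert-butyldimethylsilyloxy)-3-methylbut-3-enyl]-6-(3-methylbut-2-enyl)-5-(triisopropylsilyloxy)phenol
Product: 20 1-ethoxy-2-[(2R)-2-(tert-butyldimethylsilyloxy)-3-methylbut-3-enyl]-3-(methoxymethoxy)-4-(3-methylbut-2-enyl)-5-(triisopropylsilyloxy)benzene
Conditions: NaH, MeOCH2Cl, THF–DMF, 0 °C
Reagents that add atoms: chloromethyl methyl ether, COCCl
Why: O-Alkylation of the hindered phenoxide (Williamson-type acetal formation); both silyl ethers are stable to NaH at 0 °C. The acidic O7–H is removed before the halogen–metal exchange and the ortho-prenyl phenol can no longer cyclise.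

Step 10
Reactants: 20 1-ethoxy-2-[(2R)-2-(tert-butyldimethylsilyloxy)-3-methylbut-3-enyl]-3-(methoxymethoxy)-4-(3-methylbut-2-enyl)-5-(triisopropylsilyloxy)benzene
Product: 21 1-bromo-2-ethoxy-3-[(2R)-2-(tert-butyldimethylsilyloxy)-3-methylbut-3-enyl]-4-(methoxymethoxy)-5-(3-methylbut-2-enyl)-6-(triisopropylsilyloxy)benzene
Conditions: NBS, CH2Cl2, −78 → 0 °C, dark
Reagents that add atoms: N-bromosuccinimide, O=C1CCC(=O)N1Br
Why: Electrophilic aromatic bromination. C4a is the only unsubstituted ring position and is activated by two ortho oxygens and one para oxygen, so it should react faster than either olefin, which has no internal nucleophile left to trap a bromonium ion.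

Step 11
Reactants: 22 2,4-dihydroxyphenylacetic acid
Product: 23 methyl 2,4-dihydroxyphenylacetate
Conditions: MeOH, cat. H2SO4, reflux
Reagents that add atoms: methanol, CO
Why: Fischer esterification. In excess methanol the benzofuranone that could form from the ortho hydroxyl is reopened to the ester.

Step 12
Reactants: 23 methyl 2,4-dihydroxyphenylacetate
Product: 24 methyl 2-[2,4-bis(methoxymethoxy)phenyl]acetate
Conditions: MeOCH2Cl, i-Pr2NEt, CH2Cl2, 0 °C → rt
Reagents that add atoms: chloromethyl methyl ether, COCCl
Why: Acetal protection of both phenols with an amine base; the mild base avoids phenoxide attack on the ester.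

Step 13
Reactants: 24 methyl 2-[2,4-bis(methoxymethoxy)phenyl]acetate
Product: 25 2-[2,4-bis(methoxymethoxy)phenyl]acetaldehyde
Conditions: i-Bu2AlH (1 equiv), CH2Cl2, −78 °C; used directly
Reagents that add atoms: none
Why: Partial reduction of an ester: the tetrahedral aluminium hemiacetal is stable at −78 °C and releases the aldehyde only on work-up. The enolisable arylacetaldehyde is used without storage.

Step 14
Reactants: 21 1-bromo-2-ethoxy-3-[(2R)-2-(tert-butyldimethylsilyloxy)-3-methylbut-3-enyl]-4-(methoxymethoxy)-5-(3-methylbut-2-enyl)-6-(triisopropylsilyloxy)benzene; 25 2-[2,4-bis(methoxymethoxy)phenyl]acetaldehyde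
Product: 28 1-{2-ethoxy-3-[(2R)-2-(tert-butyldimethylsilyloxy)-3-methylbut-3-enyl]-4-(methoxymethoxy)-5-(3-methylbut-2-enyl)-6-(triisopropylsilyloxy)phenyl}-2-[2,4-bis(methoxymethoxy)phenyl]ethanol, via aryllithium 26 (not isolated), via arylcerium dichloride 27 (not isolated)
Conditions: t-BuLi (2 equiv), THF, −78 °C; CeCl3, −78 °C; then 25, −78 → −40 °C
Reagents that add atoms: none
Why: Bromine–lithium exchange, transmetalation and 1,2-addition of an organocerium reagent, which is nucleophilic but weakly basic and so adds to the enolisable aldehyde instead of deprotonating it. The bulk of the triisopropylsilyl group slows the anionic oxygen-to-carbon silyl shift (retro-Brook rearrangement) at −78 °C. The carbinol centre forms as a mixture and is oxidised away in step 15.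

Step 15
Reactants: 28 1-{2-ethoxy-3-[(2R)-2-(tert-butyldimethylsilyloxy)-3-methylbut-3-enyl]-4-(methoxymethoxy)-5-(3-methylbut-2-enyl)-6-(triisopropylsilyloxy)phenyl}-2-[2,4-bis(methoxymethoxy)phenyl]ethanol
Product: 29 1-{2-ethoxy-3-[(2R)-2-(tert-butyldimethylsilyloxy)-3-methylbut-3-enyl]-4-(methoxymethoxy)-5-(3-methylbut-2-enyl)-6-(triisopropylsilyloxy)phenyl}-2-[2,4-bis(methoxymethoxy)phenyl]ethanone
Conditions: Dess–Martin periodinane, CH2Cl2, 0 °C → rt
Reagents that add atoms: none
Why: Dess–Martin oxidation of a secondary benzylic alcohol under near-neutral conditions, compatible with the olefins, acetals and silyl ethers.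

Step 16
Reactants: 29 1-{2-ethoxy-3-[(2R)-2-(tert-butyldimethylsilyloxy)-3-methylbut-3-enyl]-4-(methoxymethoxy)-5-(3-methylbut-2-enyl)-6-(triisopropylsilyloxy)phenyl}-2-[2,4-bis(methoxymethoxy)phenyl]ethanone
Product: 30 1-{6-ethoxy-2-hydroxy-5-[(2R)-2-(tert-butyldimethylsilyloxy)-3-methylbut-3-enyl]-4-(methoxymethoxy)-3-(3-methylbut-2-enyl)phenyl}-2-[2,4-bis(methoxymethoxy)phenyl]ethanone
Conditions: n-Bu4NF (1 equiv), AcOH (1 equiv), THF, 0 °C
Reagents that add atoms: none
Why: Fluoride cleaves the aryl silyl ether, whose phenoxide is stabilised by the ortho acyl group, much faster than the secondary alkyl silyl ether. Acetic acid buffers the phenoxide and protects the enolisable ketone.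

Step 17
Reactants: 30 1-{6-ethoxy-2-hydroxy-5-[(2R)-2-(tert-butyldimethylsilyloxy)-3-methylbut-3-enyl]-4-(methoxymethoxy)-3-(3-methylbut-2-enyl)phenyl}-2-[2,4-bis(methoxymethoxy)phenyl]ethanone
Product: 32 5-ethoxy-7-(methoxymethoxy)-3-[2,4-bis(methoxymethoxy)phenyl]-6-[(2R)-2-(tert-butyldimethylsilyloxy)-3-methylbut-3-enyl]-8-(3-methylbut-2-enyl)-4H-chromen-4-one, via enaminone 31 (not isolated)
Conditions: Me2NCH(OMe)2, PhMe, 90 °C
Reagents that add atoms: N,N-dimethylformamide dimethyl acetal, COC(OC)N(C)C
Why: Condensation of the activated methylene with the formamide acetal gives enaminone 31. The only free phenol, O8a, adds in conjugate fashion and dimethylamine is eliminated (addition–elimination, 6-endo closure), which is the standard deoxybenzoin route to isoflavones. O5 is an ether and cannot compete, so the prenyl group ends on C8.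

Step 18
Reactants: 32 5-ethoxy-7-(methoxymethoxy)-3-[2,4-bis(methoxymethoxy)phenyl]-6-[(2R)-2-(tert-butyldimethylsilyloxy)-3-methylbut-3-enyl]-8-(3-methylbut-2-enyl)-4H-chromen-4-one
Product: 33 5-hydroxy-7-(methoxymethoxy)-3-[2,4-bis(methoxymethoxy)phenyl]-6-[(2R)-2-(tert-butyldimethylsilyloxy)-3-methylbut-3-enyl]-8-(3-methylbut-2-enyl)-4H-chromen-4-one
Conditions: MgI2·OEt2, PhMe–THF, 60 °C; aq. NH4Cl
Reagents that add atoms: none
Why: Chelation-assisted dealkylation: magnesium is held between the C4 carbonyl and O5, and iodide displaces the activated ethyl group by SN2. No other ether has a carbonyl partner for a six-membered chelate, and no protic acid is present to attack the olefins. Any acetal lost here would be removed in step 19 anyway.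

Step 19
Reactants: 33 5-hydroxy-7-(methoxymethoxy)-3-[2,4-bis(methoxymethoxy)phenyl]-6-[(2R)-2-(tert-butyldimethylsilyloxy)-3-methylbut-3-enyl]-8-(3-methylbut-2-enyl)-4H-chromen-4-one
Product: 34 3-(2,4-dihydroxyphenyl)-5,7-dihydroxy-6-[(2R)-2-hydroxy-3-methylbut-3-enyl]-8-(3-methylbut-2-enyl)-4H-chromen-4-one
Conditions: aq. HCl (2 M), MeOH–THF, 40 °C, monitored closely
Reagents that add atoms: none
Why: Acid-catalysed acetal exchange removes the three methoxymethyl groups and methanolysis removes the silyl ether. Both are faster than olefin protonation under dilute acid, and the C–O bond at C2'' is not broken, so the R configuration is kept.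

## Compound list

1 | ethyl 4-methylpent-3-enoate | CCOC(=O)CC=C(C)C | starting material
2 | lithium 1,1-dibromo-5-methylhexa-1,4-dien-2-olate | [Li+].[O-]C(CC=C(C)C)=C(Br)Br | intermediate
3 | lithium 5-methylhex-4-en-1-yn-1-olate | [Li+].[O-]C#CCC=C(C)C | intermediate
4 | triisopropyl(5-methylhex-4-en-1-ynyloxy)silane | CC(C)=CCC#CO[Si](C(C)C)(C(C)C)C(C)C | intermediate
5 | (R)-5-oxotetrahydrofuran-2-carboxylic acid | O=C1CC[C@H](C(=O)O)O1 | starting material
6 | (R)-5-oxotetrahydrofuran-2-carbonyl chloride | O=C1CC[C@H](C(=O)Cl)O1 | intermediate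
7 | (R)-5-acetyldihydrofuran-2(3H)-one | O=C1CC[C@H](C(C)=O)O1 | intermediate
8 | (R)-5-(prop-1-en-2-yl)dihydrofuran-2(3H)-one | O=C1CC[C@H](C(C)=C)O1 | intermediate
9 | potassium (R)-4-hydroxy-5-methylhex-5-enoate | C=C(C)[C@H](O)CCC(=O)[O-].[K+] | intermediate
10 | tert-butyldimethylsilyl (R)-4-(tert-butyldimethylsilyloxy)-5-methylhex-5-enoate | C=C(C)[C@H](O[Si](C)(C)C(C)(C)C)CCC(=O)O[Si](C)(C)C(C)(C)C | intermediate
11 | (R)-4-(tert-butyldimethylsilyloxy)-5-methylhex-5-enoyl chloride | C=C(C)[C@H](O[Si](C)(C)C(C)(C)C)CCC(=O)Cl | intermediate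
12 | ethoxyacetylene | C#COCC | starting material
13 | (R)-4-(tert-butyldimethylsilyloxy)-5-methylhexa-1,5-dien-1-one (ketene) | C=C(C)[C@H](O[Si](C)(C)C(C)(C)C)CC=C=O | intermediate
14 | 3-ethoxy-4-[(R)-2-(tert-butyldimethylsilyloxy)-3-methylbut-3-enyl]cyclobut-2-enone (both epimers at ring C4) | C=C(C)[C@H](O[Si](C)(C)C(C)(C)C)CC1C(=O)C=C1OCC | intermediate
15 | (R,Z)-6-(tert-butyldimethylsilyloxy)-3-ethoxy-7-methylocta-1,3,7-trien-1-one (vinylketene) | C=C(C)[C@H](O[Si](C)(C)C(C)(C)C)C/C=C(\OCC)C=C=O | intermediate
16 | 4-[(R,Z)-4-(tert-butyldimethylsilyloxy)-1-ethoxy-5-methylhexa-1,5-dienyl]-2-(3-methylbut-2-enyl)-3-(triisopropylsilyloxy)cyclobut-2-enone (both epimers at ring C4) | C=C(C)[C@H](O[Si](C)(C)C(C)(C)C)C/C=C(\OCC)C1C(=O)C(CC=C(C)C)=C1O[Si](C(C)C)(C(C)C)C(C)C | intermediate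
17 | (R,3E,5Z)-8-(tert-butyldimethylsilyloxy)-5-ethoxy-9-methyl-2-(3-methylbut-2-enyl)-3-(triisopropylsilyloxy)deca-1,3,5,9-tetraen-1-one (dienylketene) | C=C(C)[C@H](O[Si](C)(C)C(C)(C)C)C/C=C(\OCC)/C=C(/O[Si](C(C)C)(C(C)C)C(C)C)C(CC=C(C)C)=C=O | intermediate
18 | 5-ethoxy-6-[(R)-2-(tert-butyldimethylsilyloxy)-3-methylbut-3-enyl]-2-(3-methylbut-2-enyl)-3-(triisopropylsilyloxy)cyclohexa-2,4-dienone (both epimers at ring C6) | C=C(C)[C@H](O[Si](C)(C)C(C)(C)C)CC1C(=O)C(CC=C(C)C)=C(O[Si](C(C)C)(C(C)C)C(C)C)C=C1OCC | intermediate
19 | 3-ethoxy-2-[(2R)-2-(tert-butyldimethylsilyloxy)-3-methylbut-3-enyl]-6-(3-methylbut-2-enyl)-5-(triisopropylsilyloxy)phenol | C=C(C)[C@H](O[Si](C)(C)C(C)(C)C)Cc1c(O)c(CC=C(C)C)c(O[Si](C(C)C)(C(C)C)C(C)C)cc1OCC | intermediate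
20 | 1-ethoxy-2-[(2R)-2-(tert-butyldimethylsilyloxy)-3-methylbut-3-enyl]-3-(methoxymethoxy)-4-(3-methylbut-2-enyl)-5-(triisopropylsilyloxy)benzene | C=C(C)[C@H](O[Si](C)(C)C(C)(C)C)Cc1c(OCOC)c(CC=C(C)C)c(O[Si](C(C)C)(C(C)C)C(C)C)cc1OCC | intermediate
21 | 1-bromo-2-ethoxy-3-[(2R)-2-(tert-butyldimethylsilyloxy)-3-methylbut-3-enyl]-4-(methoxymethoxy)-5-(3-methylbut-2-enyl)-6-(triisopropylsilyloxy)benzene | C=C(C)[C@H](O[Si](C)(C)C(C)(C)C)Cc1c(OCOC)c(CC=C(C)C)c(O[Si](C(C)C)(C(C)C)C(C)C)c(Br)c1OCC | intermediate
22 | 2,4-dihydroxyphenylacetic acid | O=C(O)Cc1ccc(O)cc1O | starting material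
23 | methyl 2,4-dihydroxyphenylacetate | COC(=O)Cc1ccc(O)cc1O | intermediate
24 | methyl 2-[2,4-bis(methoxymethoxy)phenyl]acetate | COCOc1ccc(CC(=O)OC)c(OCOC)c1 | intermediate
25 | 2-[2,4-bis(methoxymethoxy)phenyl]acetaldehyde | COCOc1ccc(CC=O)c(OCOC)c1 | intermediate
26 | aryllithium from 21 (lithium on C4a) | C=C(C)[C@H](O[Si](C)(C)C(C)(C)C)Cc1c(OCOC)c(CC=C(C)C)c(O[Si](C(C)C)(C(C)C)C(C)C)c([Li])c1OCC | intermediate
27 | arylcerium dichloride from 26 (cerium on C4a) | C=C(C)[C@H](O[Si](C)(C)C(C)(C)C)Cc1c(OCOC)c(CC=C(C)C)c(O[Si](C(C)C)(C(C)C)C(C)C)c([Ce](Cl)Cl)c1OCC | intermediate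
28 | 1-{2-ethoxy-3-[(2R)-2-(tert-butyldimethylsilyloxy)-3-methylbut-3-enyl]-4-(methoxymethoxy)-5-(3-methylbut-2-enyl)-6-(triisopropylsilyloxy)phenyl}-2-[2,4-bis(methoxymethoxy)phenyl]ethanol (both epimers at the carbinol carbon) | C=C(C)[C@H](O[Si](C)(C)C(C)(C)C)Cc1c(OCOC)c(CC=C(C)C)c(O[Si](C(C)C)(C(C)C)C(C)C)c(C(O)Cc2ccc(OCOC)cc2OCOC)c1OCC | intermediate
29 | 1-{2-ethoxy-3-[(2R)-2-(tert-butyldimethylsilyloxy)-3-methylbut-3-enyl]-4-(methoxymethoxy)-5-(3-methylbut-2-enyl)-6-(triisopropylsilyloxy)phenyl}-2-[2,4-bis(methoxymethoxy)phenyl]ethanone | C=C(C)[C@H](O[Si](C)(C)C(C)(C)C)Cc1c(OCOC)c(CC=C(C)C)c(O[Si](C(C)C)(C(C)C)C(C)C)c(C(=O)Cc2ccc(OCOC)cc2OCOC)c1OCC | intermediate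
30 | 1-{6-ethoxy-2-hydroxy-5-[(2R)-2-(tert-butyldimethylsilyloxy)-3-methylbut-3-enyl]-4-(methoxymethoxy)-3-(3-methylbut-2-enyl)phenyl}-2-[2,4-bis(methoxymethoxy)phenyl]ethanone | C=C(C)[C@H](O[Si](C)(C)C(C)(C)C)Cc1c(OCOC)c(CC=C(C)C)c(O)c(C(=O)Cc2ccc(OCOC)cc2OCOC)c1OCC | intermediate
31 | 3-(dimethylamino)-1-{6-ethoxy-2-hydroxy-5-[(2R)-2-(tert-butyldimethylsilyloxy)-3-methylbut-3-enyl]-4-(methoxymethoxy)-3-(3-methylbut-2-enyl)phenyl}-2-[2,4-bis(methoxymethoxy)phenyl]prop-2-en-1-one (enaminone) | C=C(C)[C@H](O[Si](C)(C)C(C)(C)C)Cc1c(OCOC)c(CC=C(C)C)c(O)c(C(=O)C(=CN(C)C)c2ccc(OCOC)cc2OCOC)c1OCC | intermediate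
32 | 5-ethoxy-7-(methoxymethoxy)-3-[2,4-bis(methoxymethoxy)phenyl]-6-[(2R)-2-(tert-butyldimethylsilyloxy)-3-methylbut-3-enyl]-8-(3-methylbut-2-enyl)-4H-chromen-4-one | C=C(C)[C@H](O[Si](C)(C)C(C)(C)C)Cc1c(OCOC)c(CC=C(C)C)c2occ(-c3ccc(OCOC)cc3OCOC)c(=O)c2c1OCC | intermediate
33 | 5-hydroxy-7-(methoxymethoxy)-3-[2,4-bis(methoxymethoxy)phenyl]-6-[(2R)-2-(tert-butyldimethylsilyloxy)-3-methylbut-3-enyl]-8-(3-methylbut-2-enyl)-4H-chromen-4-one | C=C(C)[C@H](O[Si](C)(C)C(C)(C)C)Cc1c(OCOC)c(CC=C(C)C)c2occ(-c3ccc(OCOC)cc3OCOC)c(=O)c2c1O | intermediate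
34 | 3-(2,4-dihydroxyphenyl)-5,7-dihydroxy-6-[(2R)-2-hydroxy-3-methylbut-3-enyl]-8-(3-methylbut-2-enyl)-4H-chromen-4-one | C=C(C)[C@H](O)Cc1c(O)c(CC=C(C)C)c2occ(-c3ccc(O)cc3O)c(=O)c2c1O | target

## Step count and least certain steps

Total step count: 19. Longest linear sequence: 15 steps (from 5 through steps 2 to 10 and 14 to 19).

**Step 8 (key step).** The ethoxy group makes 14 a vinylogous ester, which may raise the temperature needed for the first ring opening to a range where the siloxyalkyne degrades or the vinylketene is consumed by dimerisation or by acylating the product phenol. Fallback: generate the same vinylketene without the electrocyclic opening, setting out from acid chloride 11. Acylation of the lithium enolate of ethyl acetate with 11 should give ethyl (R)-6-(tert-butyldimethylsilyloxy)-7-methyl-3-oxooct-7-enoate F1. Triethyl orthoformate with a trace of pyridinium p-toluenesulfonate converts it into ethyl (R,E)-6-(tert-butyldimethylsilyloxy)-3-ethoxy-7-methylocta-2,7-dienoate F2. Saponification with LiOH gives (R,E)-6-(tert-butyldimethylsilyloxy)-3-ethoxy-7-methylocta-2,7-dienoic acid F3, and its sodium salt with oxalyl chloride gives (R,E)-6-(tert-butyldimethylsilyloxy)-3-ethoxy-7-methylocta-2,7-dienoyl chloride F4. Triethylamine in the presence of 4 effects 1,4-dehydrochlorination to vinylketene 15 at or below room temperature, and the cascade through 16, 17 and 18 is completed by gentle warming. The fallback returns to the route at 19.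

**Step 1.** The α-hydrogens of the β,γ-unsaturated ester are unusually acidic, so deprotonation by the carbenoid, with loss of the ester to its dienolate and migration of the double bond, may outrun carbonyl addition. Fallback: reach the same ynolate by oxidation of an acetylide, setting out from 1. Reduction with i-Bu2AlH at −78 °C gives 4-methylpent-3-enal F5. CBr4 and PPh3 (Corey–Fuchs olefination, neutral) give 1,1-dibromo-5-methylhexa-1,4-diene F6, and n-BuLi (2 equiv) gives lithium 5-methylhex-4-en-1-yn-1-ide F7. Oxidation of F7 with lithium tert-butyl peroxide gives ynolate 3, where the fallback rejoins the route, and silylation as in step 1 gives 4.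

**Step 14.** The aryllithium carries a silyloxy group on the neighbouring carbon, and an anionic oxygen-to-carbon silyl shift would destroy the nucleophile. Proton transfer from the aldehyde is the second threat if transmetalation to cerium is incomplete. Fallback: replace the silyl group on O8a by an acetal before metalation, setting out from 21. n-Bu4NF gives 2-bromo-3-ethoxy-4-[(2R)-2-(tert-butyldimethylsilyloxy)-3-methylbut-3-enyl]-5-(methoxymethoxy)-6-(3-methylbut-2-enyl)phenol F8. NaH and chloromethyl methyl ether give 1-bromo-2-ethoxy-3-[(2R)-2-(tert-butyldimethylsilyloxy)-3-methylbut-3-enyl]-4,6-bis(methoxymethoxy)-5-(3-methylbut-2-enyl)benzene F9. t-BuLi gives the aryllithium F10, which cannot undergo a silyl shift, and CeCl3 gives the arylcerium dichloride F11. Addition to 25 gives the carbinol F12, and Dess–Martin oxidation gives 1-{2-ethoxy-3-[(2R)-2-(tert-butyldimethylsilyloxy)-3-methylbut-3-enyl]-4,6-bis(methoxymethoxy)-5-(3-methylbut-2-enyl)phenyl}-2-[2,4-bis(methoxymethoxy)phenyl]ethanone F13. MgBr2·OEt2 then removes only the acetal that can chelate with the ketone, the one on O8a. The fallback returns to the route at 30.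

**Step 18.** Iodide attack on an ethyl group is much slower than on a methyl group, so the dealkylation may stall, or may need heating that lets the Lewis acid strip acetals and then attack the prenyl group next to a freed O7. Fallback: use a boron Lewis acid for all aryl ethers at once, setting out from 32. BCl3 in CH2Cl2 at −78 → 0 °C cleaves the chelated C5 ethyl ether and the three methoxymethyl ethers and should give 3-(2,4-dihydroxyphenyl)-5,7-dihydroxy-6-[(2R)-2-(tert-butyldimethylsilyloxy)-3-methylbut-3-enyl]-8-(3-methylbut-2-enyl)-4H-chromen-4-one F14. n-Bu4NF buffered with AcOH then removes the silyl ether. The fallback returns to the route at 34 and replaces steps 18 and 19.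

**Step 19.** Protonation of the prenyl or isopropenyl olefin under protic acid would start cyclisation onto O7 or O5 (chroman or dihydrofuran formation), and ionisation of the allylic carbinol would erode the stereocentre. Fallback: two aprotic operations, setting out from 33. n-Bu4NF removes the silyl ether first and gives 3-[2,4-bis(methoxymethoxy)phenyl]-5-hydroxy-6-[(2R)-2-hydroxy-3-methylbut-3-enyl]-7-(methoxymethoxy)-8-(3-methylbut-2-enyl)-4H-chromen-4-one F15. ZnBr2 with n-PrSH in CH2Cl2 at 0 °C then cleaves the three acetals within minutes by thiol capture of the oxocarbenium ion, without free protic acid. The fallback returns to the route at 34.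

## Further compounds

F1 | step 8 | ethyl (R)-6-(tert-butyldimethylsilyloxy)-7-methyl-3-oxooct-7-enoate | C=C(C)[C@H](O[Si](C)(C)C(C)(C)C)CCC(=O)CC(=O)OCC
F2 | step 8 | ethyl (R,E)-6-(tert-butyldimethylsilyloxy)-3-ethoxy-7-methylocta-2,7-dienoate | C=C(C)[C@H](O[Si](C)(C)C(C)(C)C)CC/C(OCC)=C\C(=O)OCC
F3 | step 8 | (R,E)-6-(tert-butyldimethylsilyloxy)-3-ethoxy-7-methylocta-2,7-dienoic acid | C=C(C)[C@H](O[Si](C)(C)C(C)(C)C)CC/C(OCC)=C\C(=O)O
F4 | step 8 | (R,E)-6-(tert-butyldimethylsilyloxy)-3-ethoxy-7-methylocta-2,7-dienoyl chloride | C=C(C)[C@H](O[Si](C)(C)C(C)(C)C)CC/C(OCC)=C\C(=O)Cl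
F5 | step 1 | 4-methylpent-3-enal | CC(C)=CCC=O
F6 | step 1 | 1,1-dibromo-5-methylhexa-1,4-diene | CC(C)=CCC=C(Br)Br
F7 | step 1 | lithium 5-methylhex-4-en-1-yn-1-ide | CC(C)=CCC#C[Li]
F8 | step 14 | 2-bromo-3-ethoxy-4-[(2R)-2-(tert-butyldimethylsilyloxy)-3-methylbut-3-enyl]-5-(methoxymethoxy)-6-(3-methylbut-2-enyl)phenol | C=C(C)[C@H](O[Si](C)(C)C(C)(C)C)Cc1c(OCOC)c(CC=C(C)C)c(O)c(Br)c1OCC
F9 | step 14 | 1-bromo-2-ethoxy-3-[(2R)-2-(tert-butyldimethylsilyloxy)-3-methylbut-3-enyl]-4,6-bis(methoxymethoxy)-5-(3-methylbut-2-enyl)benzene | C=C(C)[C@H](O[Si](C)(C)C(C)(C)C)Cc1c(OCOC)c(CC=C(C)C)c(OCOC)c(Br)c1OCC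
F10 | step 14 | aryllithium from F9 (lithium on C4a) | C=C(C)[C@H](O[Si](C)(C)C(C)(C)C)Cc1c(OCOC)c(CC=C(C)C)c(OCOC)c([Li])c1OCC
F11 | step 14 | arylcerium dichloride from F10 (cerium on C4a) | C=C(C)[C@H](O[Si](C)(C)C(C)(C)C)Cc1c(OCOC)c(CC=C(C)C)c(OCOC)c([Ce](Cl)Cl)c1OCC
F12 | step 14 | 1-{2-ethoxy-3-[(2R)-2-(tert-butyldimethylsilyloxy)-3-methylbut-3-enyl]-4,6-bis(methoxymethoxy)-5-(3-methylbut-2-enyl)phenyl}-2-[2,4-bis(methoxymethoxy)phenyl]ethanol (both epimers at the carbinol carbon) | C=C(C)[C@H](O[Si](C)(C)C(C)(C)C)Cc1c(OCOC)c(CC=C(C)C)c(OCOC)c(C(O)Cc2ccc(OCOC)cc2OCOC)c1OCC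
F13 | step 14 | 1-{2-ethoxy-3-[(2R)-2-(tert-butyldimethylsilyloxy)-3-methylbut-3-enyl]-4,6-bis(methoxymethoxy)-5-(3-methylbut-2-enyl)phenyl}-2-[2,4-bis(methoxymethoxy)phenyl]ethanone | C=C(C)[C@H](O[Si](C)(C)C(C)(C)C)Cc1c(OCOC)c(CC=C(C)C)c(OCOC)c(C(=O)Cc2ccc(OCOC)cc2OCOC)c1OCC
F14 | step 18 | 3-(2,4-dihydroxyphenyl)-5,7-dihydroxy-6-[(2R)-2-(tert-butyldimethylsilyloxy)-3-methylbut-3-enyl]-8-(3-methylbut-2-enyl)-4H-chromen-4-one | C=C(C)[C@H](O[Si](C)(C)C(C)(C)C)Cc1c(O)c(CC=C(C)C)c2occ(-c3ccc(O)cc3O)c(=O)c2c1O
F15 | step 19 | 3-[2,4-bis(methoxymethoxy)phenyl]-5-hydroxy-6-[(2R)-2-hydroxy-3-methylbut-3-enyl]-7-(methoxymethoxy)-8-(3-methylbut-2-enyl)-4H-chromen-4-one | C=C(C)[C@H](O)Cc1c(OCOC)c(CC=C(C)C)c2occ(-c3ccc(OCOC)cc3OCOC)c(=O)c2c1O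
A1 | alternative 1 | 3-[2,4-bis(methoxymethoxy)phenyl]-6-{5-methyl-1-oxo-1-[(5R)-2-oxo-5-(prop-1-en-2-yl)tetrahydrofuran-3-yl]hex-4-en-2-yl}-4H-pyran-4-one | O=c1cc(C(CC=C(C)C)C(=O)C2C[C@H](C(C)=C)OC2=O)occ1-c1ccc(OCOC)cc1OCOC
A2 | alternative 1 | 3-[2,4-bis(methoxymethoxy)phenyl]-5,7-dihydroxy-6-[(2R)-2-hydroxy-3-methylbut-3-enyl]-8-(3-methylbut-2-enyl)-4H-chromen-4-one | C=C(C)[C@H](O)Cc1c(O)c(CC=C(C)C)c2occ(-c3ccc(OCOC)cc3OCOC)c(=O)c2c1O
A3 | alternative 2 | 3-[(2R)-2-(tert-butyldimethylsilyloxy)-3-methylbut-3-enyl]-6-hydroxy-2,4-bis(methoxymethoxy)-5-(3-methylbut-2-enyl)benzaldehyde | C=C(C)[C@H](O[Si](C)(C)C(C)(C)C)Cc1c(OCOC)c(CC=C(C)C)c(O)c(C=O)c1OCOC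
A4 | alternative 2 | {[2,4-bis(methoxymethoxy)phenyl]ethynyl}trimethylsilane | C[Si](C)(C)C#Cc1ccc(OCOC)cc1OCOC
A5 | alternative 2 | 3-[2,4-bis(methoxymethoxy)phenyl]-6-[(2R)-2-(tert-butyldimethylsilyloxy)-3-methylbut-3-enyl]-5,7-bis(methoxymethoxy)-8-(3-methylbut-2-enyl)-2-(trimethylsilyl)-4H-chromen-4-one | C=C(C)[C@H](O[Si](C)(C)C(C)(C)C)Cc1c(OCOC)c(CC=C(C)C)c2oc([Si](C)(C)C)c(-c3ccc(OCOC)cc3OCOC)c(=O)c2c1OCOC
A6 | alternative 3 | 4-[(2R)-2-(tert-butyldimethylsilyloxy)-3-methylbut-3-enyl]-3,5-bis(methoxymethoxy)-2-(3-methylbut-2-enyl)-6-(trimethylsilyl)phenyl trifluoromethanesulfonate | C=C(C)[C@H](O[Si](C)(C)C(C)(C)C)Cc1c(OCOC)c(CC=C(C)C)c(OS(=O)(=O)C(F)(F)F)c([Si](C)(C)C)c1OCOC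
A7 | alternative 3 | ring A aryne across C4a–C8a: 4-[(2R)-2-(tert-butyldimethylsilyloxy)-3-methylbut-3-enyl]-3,5-bis(methoxymethoxy)-6-(3-methylbut-2-enyl)benzyne | C=C(C)[C@H](O[Si](C)(C)C(C)(C)C)CC1=C(OCOC)C#CC(CC=C(C)C)=C1OCOC
A8 | alternative 3 | methyl 2-[2,4-bis(methoxymethoxy)phenyl]-3-hydroxyprop-2-enoate | COC(=O)C(=CO)c1ccc(OCOC)cc1OCOC
A9 | alternative 3 | 3-[2,4-bis(methoxymethoxy)phenyl]-6-[(2R)-2-(tert-butyldimethylsilyloxy)-3-methylbut-3-enyl]-5,7-bis(methoxymethoxy)-8-(3-methylbut-2-enyl)-4H-chromen-4-one | C=C(C)[C@H](O[Si](C)(C)C(C)(C)C)Cc1c(OCOC)c(CC=C(C)C)c2occ(-c3ccc(OCOC)cc3OCOC)c(=O)c2c1OCOC
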